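Retrosynthesis: the two MOM ethers come off last. Ring C is then cut at O1–C2 and C3–C4, giving a phenacyl ester of a ring A salicylic acid. The ester C–O bond is cut to a benzoic acid and an aryl bromomethyl ketone, and the C8–prenyl bond is traced back through olefin cross-metathesis and a Claisen shift to an O-allyl ether.
Enabling feature: C3 of ring C carries a hydroxyl and lies between the C4 carbonyl and the aryl-bearing C2. Ring C is therefore a cyclised, dehydrated 2-hydroxy-1,3-diketone, and the C3 oxygen can start as the alkyl oxygen of an ester of the C4 carboxyl carbon.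
Forward order: purchased ring A is desymmetrised as a mono-MOM ether, O-allylated, rearranged, extended to the prenyl compound and saponified. The acid is joined to the ring B bromoketone as the phenacyl ester, ring C closes in the penultimate step, and the acetals are removed.
Stereochemistry: the target has no stereocentre and its only C=C ends in two methyl groups, so nothing has to be set. The one selectivity issue (8- versus 6-prenyl) is settled by the Claisen shift from the only allylated oxygen while the other ring A oxygen stays a MOM ether.

Key step: step 8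

Assumption: methyl 2,6-dihydroxy-4-methoxybenzoate (1) is taken as purchasable; intermediates 10 and 11 are stereoisomer mixtures whose centres vanish on dehydration, so their SMILES carry no stereodescriptors.

Step 1
Reactants: 1 methyl 2,6-dihydroxy-4-methoxybenzoate
Product: 2 methyl 2-hydroxy-4-methoxy-6-(methoxymethoxy)benzoate
Conditions: MOMCl (1.05 equiv), iPr2NEt (1.2 equiv), CH2Cl2, 0 °C
Reagents that add atoms: chloromethyl methyl ether (MOMCl), COCCl
Why: MOM ether formation by O-alkylation of a phenol; the two hydroxyls are equivalent, and once one is capped the other becomes the sole hydrogen-bond donor to the ester carbonyl and reacts much more slowly, so the mono-ether should dominate.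

Step 2
Reactants: 2 methyl 2-hydroxy-4-methoxy-6-(methoxymethoxy)benzoate
Product: 3 methyl 4-methoxy-2-(methoxymethoxy)-6-(prop-2-en-1-yloxy)benzoate
Conditions: allyl bromide (1.5 equiv), K2CO3 (2 equiv), DMF, 50 °C
Reagents that add atoms: allyl bromide, C=CCBr
Why: Williamson ether synthesis on the one remaining phenol; carbonate in warm DMF is enough to break the chelate of a salicylate hydroxyl and allyl bromide is an unhindered SN2 partner.

Step 3
Reactants: 3 methyl 4-methoxy-2-(methoxymethoxy)-6-(prop-2-en-1-yloxy)benzoate
Product: 4 methyl 2-hydroxy-4-methoxy-6-(methoxymethoxy)-3-(prop-2-en-1-yl)benzoate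
Conditions: PhNEt2, 190 °C (sealed tube)
Reagents that add atoms: none
Why: Aromatic Claisen rearrangement; one ortho position of the allyl ether carries the ester, so the [3,3] shift can only end at the free ortho carbon between the oxygen and the methoxy group, which places the side chain next to the regenerated phenol and away from the MOM ether.

Step 4
Reactants: 4 methyl 2-hydroxy-4-methoxy-6-(methoxymethoxy)-3-(prop-2-en-1-yl)benzoate
Product: 5 methyl 2-hydroxy-4-methoxy-6-(methoxymethoxy)-3-(3-methylbut-2-en-1-yl)benzoate
Conditions: 2-methylbut-2-ene (excess), second-generation Grubbs catalyst (H2IMes)(PCy3)Cl2Ru=CHPh (3 mol%), CH2Cl2, 40 °C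
Reagents that add atoms: 2-methylbut-2-ene, CC=C(C)C
Why: Olefin cross-metathesis of a terminal allyl arene with excess 2-methylbut-2-ene, the standard conversion of an allyl into a prenyl group; free phenols and esters are tolerated and propene leaves as gas.

Step 5
Reactants: 5 methyl 2-hydroxy-4-methoxy-6-(methoxymethoxy)-3-(3-methylbut-2-en-1-yl)benzoate
Product: 6 2-hydroxy-4-methoxy-6-(methoxymethoxy)-3-(3-methylbut-2-en-1-yl)benzoic acid
Conditions: KOH (6 equiv), MeOH/H2O (3:1), 70 °C; then 1 M HCl to pH 3–4, 0 °C
Reagents that add atoms: potassium hydroxide, [K+].[OH-]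
Why: Ester saponification; MOM ether and prenyl group are inert to hot hydroxide, and cold acidification only to pH 3–4 should spare the acetal and avoid protodecarboxylation of the electron-rich acid, which is used at once.

Step 6
Reactants: 7 2-bromo-1-(4-hydroxyphenyl)ethanone
Product: 8 2-bromo-1-[4-(methoxymethoxy)phenyl]ethanone
Conditions: MOMCl (1.3 equiv), iPr2NEt (1.4 equiv, added last), CH2Cl2, 0 °C
Reagents that add atoms: chloromethyl methyl ether (MOMCl), COCCl
Why: MOM ether formation; the alpha-chloro ether is a far faster electrophile than the bromoketone, so with MOMCl present before the hindered amine the phenoxide should be capped before it can alkylate a second molecule.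

Step 7
Reactants: 6 2-hydroxy-4-methoxy-6-(methoxymethoxy)-3-(3-methylbut-2-en-1-yl)benzoic acid; 8 2-bromo-1-[4-(methoxymethoxy)phenyl]ethanone
Product: 9 2-[4-(methoxymethoxy)phenyl]-2-oxoethyl 2-hydroxy-4-methoxy-6-(methoxymethoxy)-3-(3-methylbut-2-en-1-yl)benzoate
Conditions: KHCO3 (1.2 equiv), DMF, rt
Reagents that add atoms: none
Why: Phenacyl ester formation by SN2 O-alkylation of a carboxylate with an alpha-bromo ketone; hydrogen carbonate ionises only the acid, so the chelated phenol stays free and the methylene is not enolised.

Step 8
Reactants: 9 2-[4-(methoxymethoxy)phenyl]-2-oxoethyl 2-hydroxy-4-methoxy-6-(methoxymethoxy)-3-(3-methylbut-2-en-1-yl)benzoate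
Product: 12 3-hydroxy-7-methoxy-5-(methoxymethoxy)-2-[4-(methoxymethoxy)phenyl]-8-(3-methylbut-2-en-1-yl)-4H-chromen-4-one, via 2-hydroxy-1,3-diketone 10 (not isolated), via cyclic hemiketal 11 (not isolated)
Conditions: LiN(SiMe3)2 (3.5 equiv), THF, −78 to 0 °C; then AcOH (excess), 60 °C
Reagents that add atoms: none
Why: The base forms the phenoxide and then the enolate of the phenacyl ketone, whose alpha carbon (future C3) adds 3-exo-trig to the ester carbonyl (future C4); the lithium oxiranolate opens by cleavage of the old ester C–O bond, so the ring A aroyl group moves from oxygen to carbon and the former ester oxygen stays on C3 as the alkoxide of diketone 10. The closest known reactions are the base-induced 1,2-acyl shift of alpha-ketol esters to alpha-hydroxy beta-diketones and the rearrangement of phenacyl esters of anthranilic and salicylic acids to 3-hydroxy-4-quinolones and 3-hydroxyflavones; the last stage is the cyclodehydration that ends a Baker–Venkataraman flavone synthesis. The surplus base converts 10 into its stabilised enolate, which draws the ketol ester/diketone equilibrium to the C-acylated side. On acidification the free phenol adds to the ring B ketone (6-exo-trig, O1–C2) to give hemiketal 11, and loss of water across C2–C3 gives the aromatic pyranone, so no stereocentre remains. The step needs a regioselective ring closure: only the hydroxyl beside the prenyl group is free and the other ring A oxygen is a MOM ether, so only the 8-prenyl isomer can form, and the chelating lithium phenoxide also activates the hindered ester carbonyl.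

Step 9
Reactants: 12 3-hydroxy-7-methoxy-5-(methoxymethoxy)-2-[4-(methoxymethoxy)phenyl]-8-(3-methylbut-2-en-1-yl)-4H-chromen-4-one
Product: 13 isoanhydroicaritin, 3,5-dihydroxy-2-(4-hydroxyphenyl)-7-methoxy-8-(3-methylbut-2-en-1-yl)-4H-chromen-4-one
Conditions: HCl (1.25 M in MeOH), 40 °C
Reagents that add atoms: none
Why: Acid-catalysed cleavage of both MOM acetals by transacetalisation to methanol; the prenyl group now sits between a methoxy group and the ring oxygen, so no ortho hydroxyl is available for chroman formation under the mild acid.

Compound list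
1 | methyl 2,6-dihydroxy-4-methoxybenzoate | COC(=O)c1c(O)cc(OC)cc1O | starting material
2 | methyl 2-hydroxy-4-methoxy-6-(methoxymethoxy)benzoate | COC(=O)c1c(O)cc(OC)cc1OCOC | intermediate
3 | methyl 4-methoxy-2-(methoxymethoxy)-6-(prop-2-en-1-yloxy)benzoate | COC(=O)c1c(OCC=C)cc(OC)cc1OCOC | intermediate
4 | methyl 2-hydroxy-4-methoxy-6-(methoxymethoxy)-3-(prop-2-en-1-yl)benzoate | COC(=O)c1c(O)c(CC=C)c(OC)cc1OCOC | intermediate
5 | methyl 2-hydroxy-4-methoxy-6-(methoxymethoxy)-3-(3-methylbut-2-en-1-yl)benzoate | COC(=O)c1c(O)c(CC=C(C)C)c(OC)cc1OCOC | intermediate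
6 | 2-hydroxy-4-methoxy-6-(methoxymethoxy)-3-(3-methylbut-2-en-1-yl)benzoic acid | OC(=O)c1c(O)c(CC=C(C)C)c(OC)cc1OCOC | intermediate
7 | 2-bromo-1-(4-hydroxyphenyl)ethanone | O=C(CBr)c1ccc(O)cc1 | starting material
8 | 2-bromo-1-[4-(methoxymethoxy)phenyl]ethanone | COCOc1ccc(C(=O)CBr)cc1 | intermediate
9 | 2-[4-(methoxymethoxy)phenyl]-2-oxoethyl 2-hydroxy-4-methoxy-6-(methoxymethoxy)-3-(3-methylbut-2-en-1-yl)benzoate | COc1cc(OCOC)c(C(=O)OCC(=O)c2ccc(OCOC)cc2)c(O)c1CC=C(C)C | intermediate
10 | 2-hydroxy-1-[2-hydroxy-4-methoxy-6-(methoxymethoxy)-3-(3-methylbut-2-en-1-yl)phenyl]-3-[4-(methoxymethoxy)phenyl]propane-1,3-dione (racemic) | COc1cc(OCOC)c(C(=O)C(O)C(=O)c2ccc(OCOC)cc2)c(O)c1CC=C(C)C | intermediate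
11 | 2,3-dihydroxy-7-methoxy-5-(methoxymethoxy)-2-[4-(methoxymethoxy)phenyl]-8-(3-methylbut-2-en-1-yl)-2,3-dihydro-4H-chromen-4-one (mixture of stereoisomers) | COc1cc(OCOC)c2c(c1CC=C(C)C)OC(O)(c1ccc(OCOC)cc1)C(O)C2=O | intermediate
12 | 3-hydroxy-7-methoxy-5-(methoxymethoxy)-2-[4-(methoxymethoxy)phenyl]-8-(3-methylbut-2-en-1-yl)-4H-chromen-4-one | COc1cc(OCOC)c2c(=O)c(O)c(-c3ccc(OCOC)cc3)oc2c1CC=C(C)C | intermediate
13 | isoanhydroicaritin, 3,5-dihydroxy-2-(4-hydroxyphenyl)-7-methoxy-8-(3-methylbut-2-en-1-yl)-4H-chromen-4-one | COc1cc(O)c2c(=O)c(O)c(-c3ccc(O)cc3)oc2c1CC=C(C)C | target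

Total step count: 9.
Longest linear sequence: 8 steps (steps 1–5, 7, 8 and 9); step 6 is a one-step side branch.

Steps most likely to fail

Step 8. The enolate carbon may fail to add to the ester carbonyl, which is flanked by two ortho oxygen substituents and deactivated by the phenoxide, so that ester cleavage or intermolecular condensation takes over. The fallback sets out from acid 6, comes back at 12, and builds ring C by the classical chalcone route. Excess MeLi in THF (0 °C to rt) should convert 6, through its lithium salts, into the methyl ketone 1-[2-hydroxy-4-methoxy-6-(methoxymethoxy)-3-(3-methylbut-2-en-1-yl)phenyl]ethanone F1. Claisen–Schmidt condensation of this ketone with commercial 4-(methoxymethoxy)benzaldehyde (KOH, EtOH, rt) should give the chalcone (E)-1-[2-hydroxy-4-methoxy-6-(methoxymethoxy)-3-(3-methylbut-2-en-1-yl)phenyl]-3-[4-(methoxymethoxy)phenyl]prop-2-en-1-one F2. Algar–Flynn–Oyamada oxidation (H2O2, NaOH, MeOH, 0 °C) then closes ring C with the C3 hydroxyl in place and gives 12; alkaline peroxide does not touch the isolated prenyl double bond. The 6'-alkoxy group is known to open a competing aurone channel in this oxidation, so 12 would have to be separated from that isomer, and this path is held in reserve only.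

Step 5. Hydroxide attack at the doubly ortho-substituted, phenoxide-deactivated ester carbonyl may be too slow, and the electron-rich salicylic acid may lose CO2 on acidification. The fallback sets out from ester 5, comes back at 9, and cleaves the ester at the methyl carbon instead of the acyl carbon. LiI in refluxing pyridine should demethylate 5 by SN2 attack of iodide and give lithium 2-hydroxy-4-methoxy-6-(methoxymethoxy)-3-(3-methylbut-2-en-1-yl)benzoate F3, the iodomethane being trapped by pyridine. After evaporation the salt is dissolved in DMF and alkylated directly with bromoketone 8 at rt to give 9, so the free acid is never formed.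

Step 3. At the temperature a plain allyl ether needs, the MOM acetal may be lost or transferred and the rearrangement may stay incomplete. The fallback sets out from phenol 2, comes back at 5, and uses a tertiary ether that rearranges at much lower temperature and delivers the prenyl group directly, so no metathesis is needed. O-Alkylation of 2 with 3-chloro-3-methylbut-1-yne (DBU, CuCl2 cat., MeCN, 0 °C) should give methyl 4-methoxy-2-(methoxymethoxy)-6-[(2-methylbut-3-yn-2-yl)oxy]benzoate F4. Semi-hydrogenation (H2, Pd/CaCO3 poisoned with Pb(OAc)2, quinoline, EtOAc, rt) should give methyl 4-methoxy-2-(methoxymethoxy)-6-[(2-methylbut-3-en-2-yl)oxy]benzoate F5. Claisen rearrangement of this 1,1-dimethylallyl ether (PhNEt2, about 130 °C) again ends at the only free ortho carbon and gives 5.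

Further compounds
F1 | step 8 | 1-[2-hydroxy-4-methoxy-6-(methoxymethoxy)-3-(3-methylbut-2-en-1-yl)phenyl]ethanone | CC(=O)c1c(O)c(CC=C(C)C)c(OC)cc1OCOC
F2 | step 8 | (E)-1-[2-hydroxy-4-methoxy-6-(methoxymethoxy)-3-(3-methylbut-2-en-1-yl)phenyl]-3-[4-(methoxymethoxy)phenyl]prop-2-en-1-one | COCOc1ccc(/C=C/C(=O)c2c(O)c(CC=C(C)C)c(OC)cc2OCOC)cc1
F3 | step 5 | lithium 2-hydroxy-4-methoxy-6-(methoxymethoxy)-3-(3-methylbut-2-en-1-yl)benzoate | [Li+].[O-]C(=O)c1c(O)c(CC=C(C)C)c(OC)cc1OCOC
F4 | step 3 | methyl 4-methoxy-2-(methoxymethoxy)-6-[(2-methylbut-3-yn-2-yl)oxy]benzoate | COC(=O)c1c(OCOC)cc(OC)cc1OC(C)(C)C#C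
F5 | step 3 | methyl 4-methoxy-2-(methoxymethoxy)-6-[(2-methylbut-3-en-2-yl)oxy]benzoate | COC(=O)c1c(OCOC)cc(OC)cc1OC(C)(C)C=C
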